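**Conventions.** Core numbering: C1 and C5 are the bridgeheads, ring A = C1-C2-C3-C4-C5-C9 (aroyl on C3), ring B = C1-C8-C7-C6-C5-C9, C9 is the bridging ketone. At C7, "exo" is the face turned away from ring A and "endo" the face turned toward it. "Axial" and "equatorial" at C8 refer to the chair of ring B; axial is syn to C9.

**Assumption.** The target is drawn as its C2-keto/C4-enol tautomer; the enolised triketone is a set of rapidly interconverting tautomers, and the route delivers that mixture.

## The problem

Compound 30 is a bicyclo[3.3.1]nonane-2,4,9-trione in which rings A and B share C1, C5 and C9. Ring A is an enolised, C3-aroylated triketone, and ring B carries all the sp3 stereochemistry. There are four stereocentres: the quaternary bridgeheads C1 and C5 (tied to each other by the bridge), the quaternary C8 next to C1 (methyl equatorial, 4-methylpent-3-enyl axial), and C7 with its prenyl group endo, the less stable orientation. C8 is the only centre that can be set by a reagent-controlled reaction on an acyclic alkene. Once C8 is bonded to C1, the relation of C8 to C1 and C5 is a question of ring-closure geometry, and C7 must then be set kinetically by bringing hydrogen to the exo face. The C1-C8 bond joins two fully substituted carbons and is the hardest bond to make. Four trisubstituted alkenes exclude hydrogenation and strong acid, the catechol is oxidation-prone and must be masked, and the enolised triketone cyclises onto prenyl groups in acid and is best carried as a methyl vinylogous ester. The enabling feature is that C5 carries two constitutionally identical arms, C9-C1 and C4-C3. If both are methyl enol ethers, ring A is a symmetrical cyclohexa-1,4-diene available from an arene, and C5 stays prochiral until C8 is bonded to C1.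

## Retrosynthesis

**Unmasking, 30 from 28.** The O-methyl bond at C4 and the two O-Si bonds of the catechol are cut. The methyl vinylogous ester keeps ring A in one defined form, which makes the lithiations at C1 and C3 regiochemically clean, and silyl ethers survive them. One hydroxide treatment should remove all three groups, passing through 29.

**C3-aroyl bond, 28 from 22 and 26.** The aryl ketone is electrophilic and reducible, so it is introduced last, after the borane, ylide and amide-base steps. With C1 already quaternary, C3-H is the only acidic site in 22. Acid chloride 26 comes from 3,4-dihydroxybenzoic acid 23 through acid 25.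

**C1-prenyl bond, 22 from 20 and 6.** The bridgehead is alkylated through its lithium derivative. This cut comes after the C7 work, because a C7 ketone would not survive the amide base. It comes before the aroylation, because the aryl ketone would not survive either. The forward step must deprotonate C1 and not C3.

**C7 side chain, 20 from 17 and 18, 17 from 16, 16 from 15.** The prenyl group is cut between its CH2 and CH carbons, leading to a C7 methylene and 1-bromo-2-methylpropene 18. The methylene goes back to the C7 ketone 16 and that to the C7 alcohol 15. A carbon nucleophile or radical trap at C7 would enter from the open exo face and give the exo epimer. Adding hydrogen last, from the exo face, gives the endo prenyl group. The price is an oxidation and a methylenation. The forward steps must pick the C7 carbonyl out of three and the 1,1-disubstituted alkene out of three.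

**C2 oxidation, 15 from 13.** The C2 carbonyl is traced to an allylic C-H oxidation directed by the C3=C4 enol ether. The alternative of carrying a third oxygen on the arene would destroy the symmetry that the key step needs.

**C1-C8 bond, 13 from 10 (key cut).** Cutting C1-C8 opens ring B and returns C8 to the tertiary carbon of an epoxide and C1 to an enol ether carbon. The precursor 10 has no ring stereocentre; its only stereocentres are the two epoxide carbons. The forward reaction must open the epoxide at C8 with inversion, choose one of the two enol ether arms, and leave the other arm intact for the C2 oxidation.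

**C5-C6 and C5-prenyl bonds, 10 from 8 and 3, 8 from 5 and 6, 5 from 4.** Both bonds at C5 are made by alkylating the doubly allylic carbon of 1,5-dimethoxycyclohexa-1,4-diene 5, the Birch product of 1,3-dimethoxybenzene 4. Prenyl bromide 6 goes on first and the valuable epoxy bromide 3 second, which keeps the route convergent.

**Epoxide, 3 from 2 from 1.** The bromide 3 comes from epoxy alcohol 2, and 2 from nerol 1 by tartrate-controlled epoxidation. Nerol and not geraniol is required, so that inversion at C8 leaves the 4-methylpent-3-enyl group axial.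

## Roads not taken

**Alternative 1:** Ring B would be cut at C5-C6 and C7-C8, back to the (Z)-2-silyloxy diene A1 and 3-acryloyloxazolidin-2-one A2. In the forward step Cu(SbF6)2 with (S,S)-tert-butyl-bis(oxazoline) (divalent copper, chelated by the imide) would catalyse Mukaiyama-Michael addition of C5 to A2. The resulting imide enolate would then add to C8 and close ring B, giving keto imide A3.

- Merits: the step is catalytic and enantioselective, it builds ring B from acyclic pieces, and it places a carbon substituent on C7 from the start.
- Weak points: the second Michael addition must create the quaternary C8 on a β,β-disubstituted enone. The C7/C8 relation depends on the geometric purity of A1. A3 is only ring B, so ring A must still be annulated across C1 and C5 with a three-carbon 1,3-dielectrophile, next to the quaternary C8. The bridgehead configuration relative to C7 and C8 would be decided in that annulation without a clear controlling element. The imide also needs several steps to become a prenyl group.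
- Comparison: Alternative 1 is better at C7, where the chosen plan spends steps 8 to 10 exchanging oxygen for prenyl. The chosen plan sets against this that one step delivers the whole bicyclic core with C1, C5 and C8 fixed, from a ring A that costs two steps.

**Alternative 2:** Ring A would be cut at C3=C4, back to the alkynyl aldehyde A4, a fully substituted ring B ketone with the aldehyde on C5 and the aryl propargyl silyl ether on C1. In the forward step AgSbF6 (monovalent silver) would promote [2+2] addition of the aldehyde to the alkyne, and opening of the oxetene would close ring A and create the aroyl ketone in A5.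

- Merits: the ring closure also installs the aroyl group, so no late lithiation at C3 is needed, and all four stereocentres are in place before the ring closes.
- Weak points: A4 already contains C1, C5 and C8 as contiguous quaternary centres with the two arms cis, so the stereochemical problem is moved, not solved. A cationic silver salt next to an aldehyde and four trisubstituted alkenes invites carbonyl-ene and Prins closures. A5 has C2 at the alcohol level, with an extra stereocentre, and C4 as a vinylic C-H that must still be oxidised at a hindered position.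
- Comparison: Alternative 2 is more elegant at C3. The chosen plan has the ring A oxygens at C4 and C9 from the arene and needs one oxidation at C2, and its precursor 10 is five steps from commodity materials.

**Alternative 3:** Ring A would be cut at C1-C2, back to the silyl enol ether ynone A6. In the forward step [(tBu2(biphenyl-2-yl)P)Au(NCMe)]SbF6 (monovalent gold) would activate the ethoxyalkynone, and the tetrasubstituted silyl enol ether would attack through C1 in a 6-endo-dig closure, giving the 2-ethoxy enone A7.

- Merits: the congested C1 bridgehead is formed intramolecularly under neutral conditions, with the C1 prenyl group already present. A7 is at the trione oxidation level, so only aroylation and unmasking would remain. After its key step this is the shortest end-game of all four plans.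
- Weak points: A6 needs C5, C7 and C8 set in a monocyclic ketone, where the relation of C5 to C7 and C8 rests on substrate-controlled alkylation or acylation next to a ring carrying an axial chain. The hindered tetrasubstituted silyl enol ether beside the quaternary C8 must be made. The ring B ketone needs its own asymmetric entry.
- Comparison: Alternative 3 is shorter after the ring closure and avoids the bridgehead lithiation of step 11. The chosen plan is shorter before the ring closure, and it fixes the C5 to C8 relation through the ring-closure transition state, where A6 would depend on substrate control.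

Key step: step 6

## Route

Step 1
Reactants: 1 nerol
Product: 2 (2R,3S)-2,3-epoxynerol
Conditions: Ti(OiPr)4 (cat.), D-(−)-diethyl tartrate (cat.), t-BuOOH, 4 Å molecular sieves, CH2Cl2, −20 °C
Reagents that add atoms: tert-butyl hydroperoxide, CC(C)(C)OO
Why: Katsuki-Sharpless asymmetric epoxidation; only the allylic 2,3-alkene binds to titanium, the D-(−)-tartrate complex delivers oxygen to the face that gives 2R, and the Z geometry then fixes 3S and a cis epoxide; the 6,7-alkene is untouched.

Step 2
Reactants: 2 (2R,3S)-2,3-epoxynerol
Product: 3 (2S,3S)-2-(bromomethyl)-3-methyl-3-(4-methylpent-3-enyl)oxirane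
Conditions: PPh3, CBr4, 2,6-lutidine, CH2Cl2, −20 °C → 0 °C
Reagents that add atoms: tetrabromomethane, BrC(Br)(Br)Br
Why: Appel reaction; bromide displaces the alkoxyphosphonium group at the primary carbon, the epoxide carbons are not involved (the descriptor at C2 changes only because of the priority rules), and the base traps traces of HBr.

Step 3
Reactants: 4 1,3-dimethoxybenzene
Product: 5 1,5-dimethoxycyclohexa-1,4-diene
Conditions: Li, NH3 (l), t-BuOH, THF, −78 °C → −33 °C
Reagents that add atoms: none
Why: Birch reduction; the two methoxy groups direct protonation to the carbon between them and to the carbon para to it, giving the 2,5-dihydro isomer with both enol ethers in place.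

Step 4
Reactants: 5 1,5-dimethoxycyclohexa-1,4-diene; 6 prenyl bromide
Product: 8 1,5-dimethoxy-6-(3-methylbut-2-enyl)cyclohexa-1,4-diene, via cyclohexadienyllithium 7 (not isolated)
Conditions: t-BuLi, THF, −78 °C; then 6, −78 °C → 0 °C
Reagents that add atoms: none
Why: Deprotonation at the doubly allylic carbon flanked by the two methoxy-bearing carbons gives a cyclohexadienyl anion, which is alkylated at its central carbon (kinetic site), so the 1,4-diene is kept.

Step 5
Reactants: 8 1,5-dimethoxy-6-(3-methylbut-2-enyl)cyclohexa-1,4-diene; 3 (2S,3S)-2-(bromomethyl)-3-methyl-3-(4-methylpent-3-enyl)oxirane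
Product: 10 1,5-dimethoxy-6-{[(2R,3S)-3-methyl-3-(4-methylpent-3-enyl)oxiran-2-yl]methyl}-6-(3-methylbut-2-enyl)cyclohexa-1,4-diene, via tertiary cyclohexadienyllithium 9 (not isolated)
Conditions: t-BuLi, THF, −78 °C; then 3, −78 °C → −20 °C
Reagents that add atoms: none
Why: Second alkylation of the same carbon; the anion attacks the primary bromide in preference to the di- and trisubstituted epoxide carbons, and the new quaternary C5 is not a stereocentre because its two ring arms are identical.

Step 6
Reactants: 10 1,5-dimethoxy-6-{[(2R,3S)-3-methyl-3-(4-methylpent-3-enyl)oxiran-2-yl]methyl}-6-(3-methylbut-2-enyl)cyclohexa-1,4-diene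
Product: 13 7-exo-hydroxy-4-methoxy-8-methyl-5-(3-methylbut-2-enyl)-8-(4-methylpent-3-enyl)bicyclo[3.3.1]non-3-en-9-one, via bridged methyl ketal 11 (not isolated), via C7 trimethylsilyl ether 12 (not isolated)
Conditions: Me3SiOTf (cat.), 2,6-lutidine, CH2Cl2, −78 °C; then Me3SiI, −78 °C → 0 °C; then K2CO3, MeOH, 0 °C
Reagents that add atoms: none
Why: Me3SiOTf silylates the epoxide oxygen and the enol ether carbon C1 attacks the tertiary, cation-stabilising C8 anti to the departing oxygen, so C8 is inverted and the C7-O bond is retained; the closest known reaction type is the Lewis-acid epoxide-opening cation-olefin cyclisation of cyclohexadiene bis(enol ethers) to bicyclo[3.3.1]nonan-9-ones with a quaternary carbon. Ring B closes in the 6-endo mode at the epoxide (6-enolendo for the nucleophile), preferred over 5-exo attack at C7 because positive charge builds up at the tertiary carbon. C8 is controlled by the 3S epoxide carbon of step 1 together with the Z geometry of nerol, which after inversion leaves the 4-methylpent-3-enyl group axial and the methyl group equatorial on ring B. C1 and C5 are controlled by group selection: only one of the two diastereotopic enol ether arms reaches C8 through a chair in which the C7-O bond is equatorial and ring A is axial on the forming ring, while the other arm would need a boat. The step needs the enol ether to win over three trisubstituted alkenes as the nucleophile, which its far higher nucleophilicity secures, and 2,6-lutidine keeps the medium free of acid so that the second enol ether survives. The C9 oxocarbenium ion is expected to be captured by the C7 silyloxy group, giving bridged ketal 11 and releasing the silyl triflate, which therefore acts catalytically. Me3SiI then silylates the strained bridging oxygen, iodide removes the O-methyl group from the re-formed oxocarbenium ion to give ketone 12, and K2CO3 in methanol frees the C7 hydroxyl of 13.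

Step 7
Reactants: 13 7-exo-hydroxy-4-methoxy-8-methyl-5-(3-methylbut-2-enyl)-8-(4-methylpent-3-enyl)bicyclo[3.3.1]non-3-en-9-one
Product: 15 7-exo-hydroxy-4-methoxy-8-methyl-5-(3-methylbut-2-enyl)-8-(4-methylpent-3-enyl)bicyclo[3.3.1]non-3-ene-2,9-dione, via C2 tert-butyl peroxide 14 (not isolated)
Conditions: PhI(OAc)2, t-BuOOH, K2CO3, EtOAc, −20 °C
Reagents that add atoms: tert-butyl hydroperoxide, CC(C)(C)OO
Why: Radical allylic oxidation; the tert-butylperoxy radical abstracts the C2 hydrogen activated by the electron-rich enol ether, the allyl radical is trapped at C2 (C4 is substituted and flanked by the quaternary C5), and Kornblum-DeLaMare fragmentation of the peroxide gives the vinylogous ester; the prenyl allylic positions are far less activated, and any C7 alcohol oxidised here converges in step 8.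

Step 8
Reactants: 15 7-exo-hydroxy-4-methoxy-8-methyl-5-(3-methylbut-2-enyl)-8-(4-methylpent-3-enyl)bicyclo[3.3.1]non-3-ene-2,9-dione
Product: 16 4-methoxy-8-methyl-5-(3-methylbut-2-enyl)-8-(4-methylpent-3-enyl)bicyclo[3.3.1]non-3-ene-2,7,9-trione
Conditions: Dess-Martin periodinane, NaHCO3, CH2Cl2, 0 °C → rt
Reagents that add atoms: none
Why: Dess-Martin oxidation of a hindered secondary alcohol under buffered conditions; the C7 stereocentre, which served only as the handle left by the epoxide, is removed on purpose.

Step 9
Reactants: 16 4-methoxy-8-methyl-5-(3-methylbut-2-enyl)-8-(4-methylpent-3-enyl)bicyclo[3.3.1]non-3-ene-2,7,9-trione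
Product: 17 4-methoxy-8-methyl-7-methylidene-5-(3-methylbut-2-enyl)-8-(4-methylpent-3-enyl)bicyclo[3.3.1]non-3-ene-2,9-dione
Conditions: Ph3PCH3Br, KN(SiMe3)2, THF, 0 °C → rt
Reagents that add atoms: methyltriphenylphosphonium bromide, C[P+](c1ccccc1)(c1ccccc1)c1ccccc1.[Br-]
Why: Wittig methylenation; the C7 ketone has a CH2 neighbour and should react before the bridging C9 ketone (flanked by the quaternary C5 and the branched C1) and before the deactivated vinylogous ester carbonyl at C2; an amide base leaves no alkoxide that could open the C2/C9 dicarbonyl unit.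

Step 10
Reactants: 17 4-methoxy-8-methyl-7-methylidene-5-(3-methylbut-2-enyl)-8-(4-methylpent-3-enyl)bicyclo[3.3.1]non-3-ene-2,9-dione; 18 1-bromo-2-methylprop-1-ene
Product: 20 4-methoxy-8-methyl-5,7-endo-bis(3-methylbut-2-enyl)-8-(4-methylpent-3-enyl)bicyclo[3.3.1]non-3-ene-2,9-dione, via B-alkyl-9-borabicyclo[3.3.1]nonane 19 (not isolated)
Conditions: 9-BBN, THF, 0 °C → rt; then 18, PdCl2(dppf) (cat.), AsPh3, Cs2CO3, DMF/H2O, rt
Reagents that add atoms: none
Why: 9-BBN hydroborates the 1,1-disubstituted alkene far faster than the trisubstituted ones and puts boron on the CH2 carbon; hydrogen reaches C7 from the exo face because the endo face is covered by C2 to C4 of ring A, so the CH2-B group is endo and C7 has the configuration of the target; B-alkyl Suzuki-Miyaura coupling with vinyl bromide 18 then completes the prenyl group.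

Step 11
Reactants: 20 4-methoxy-8-methyl-5,7-endo-bis(3-methylbut-2-enyl)-8-(4-methylpent-3-enyl)bicyclo[3.3.1]non-3-ene-2,9-dione; 6 prenyl bromide
Product: 22 4-methoxy-8-methyl-1,5,7-endo-tris(3-methylbut-2-enyl)-8-(4-methylpent-3-enyl)bicyclo[3.3.1]non-3-ene-2,9-dione, via C1 bridgehead lithium derivative 21 (not isolated)
Conditions: LiN(iPr)2, THF, −78 °C; then 6, −78 °C → 0 °C
Reagents that add atoms: none
Why: Bridgehead lithiation-alkylation; lithium diisopropylamide removes the C1 hydrogen flanked by the C2 and C9 carbonyls (base-dependent regioselectivity known for methyl enol ethers of bicyclo[3.3.1]nonane-2,4,9-triones), and the pyramidal bridgehead carbanion can only be alkylated with retention.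

Step 12
Reactants: 23 3,4-dihydroxybenzoic acid
Product: 25 3,4-bis(tert-butyldimethylsilyloxy)benzoic acid, via tris-silylated silyl ester 24 (not isolated)
Conditions: t-BuMe2SiCl, imidazole, DMF, rt; then AcOH, THF/H2O, rt
Reagents that add atoms: tert-butyldimethylsilyl chloride, CC(C)(C)[Si](C)(C)Cl
Why: Exhaustive silylation followed by selective hydrolysis of the labile silyl ester; the aryl silyl ethers are stable to dilute acetic acid.

Step 13
Reactants: 25 3,4-bis(tert-butyldimethylsilyloxy)benzoic acid
Product: 26 3,4-bis(tert-butyldimethylsilyloxy)benzoyl chloride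
Conditions: (COCl)2, DMF (cat.), CH2Cl2, 0 °C → rt; used crude
Reagents that add atoms: oxalyl chloride, ClC(=O)C(Cl)=O
Why: Acid chloride formation through the chloroiminium (Vilsmeier-type) activator; aryl silyl ethers tolerate the conditions.

Step 14
Reactants: 22 4-methoxy-8-methyl-1,5,7-endo-tris(3-methylbut-2-enyl)-8-(4-methylpent-3-enyl)bicyclo[3.3.1]non-3-ene-2,9-dione; 26 3,4-bis(tert-butyldimethylsilyloxy)benzoyl chloride
Product: 28 3-[3,4-bis(tert-butyldimethylsilyloxy)benzoyl]-4-methoxy-8-methyl-1,5,7-endo-tris(3-methylbut-2-enyl)-8-(4-methylpent-3-enyl)bicyclo[3.3.1]non-3-ene-2,9-dione, via C3 vinyllithium 27 (not isolated)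
Conditions: lithium 2,2,6,6-tetramethylpiperidide, THF, −78 °C; then 26, −78 °C → −40 °C
Reagents that add atoms: none
Why: Lithiation of the vinylic C3-H between the C2 carbonyl and the C4 methoxy group (α-lithiation of a vinylogous ester), the only acidic site left, followed by C-acylation with the acid chloride; no stereocentre is touched.

Step 15
Reactants: 28 3-[3,4-bis(tert-butyldimethylsilyloxy)benzoyl]-4-methoxy-8-methyl-1,5,7-endo-tris(3-methylbut-2-enyl)-8-(4-methylpent-3-enyl)bicyclo[3.3.1]non-3-ene-2,9-dione
Product: 30 (1S,5S,7S,8R)-3-(3,4-dihydroxybenzoyl)-4-hydroxy-8-methyl-1,5,7-tris(3-methylbut-2-enyl)-8-(4-methylpent-3-enyl)bicyclo[3.3.1]non-3-ene-2,9-dione, via catechol methyl enol ether 29 (not isolated)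
Conditions: LiOH, dioxane/H2O (degassed), rt → 90 °C; then cold dilute HCl to pH 3
Reagents that add atoms: water (as hydroxide), O
Why: Hydroxide cleaves the aryl silyl ethers at silicon, then adds to C4 of the aroyl-activated vinylogous ester and expels methoxide (addition-elimination); C7 is not α to a carbonyl and the other centres are quaternary, so nothing can epimerise, and oxygen is excluded to protect the catecholate.

## Compound list

1 | nerol, (2Z)-3,7-dimethylocta-2,6-dien-1-ol | CC(C)=CCC/C(C)=C\CO | starting material
2 | (2R,3S)-2,3-epoxynerol, [(2R,3S)-3-methyl-3-(4-methylpent-3-enyl)oxiran-2-yl]methanol | OC[C@H]1O[C@@]1(C)CCC=C(C)C | intermediate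
3 | (2S,3S)-2-(bromomethyl)-3-methyl-3-(4-methylpent-3-enyl)oxirane | BrC[C@H]1O[C@@]1(C)CCC=C(C)C | intermediate
4 | 1,3-dimethoxybenzene | COc1cccc(OC)c1 | starting material
5 | 1,5-dimethoxycyclohexa-1,4-diene | COC1=CCC=C(OC)C1 | intermediate
6 | prenyl bromide, 1-bromo-3-methylbut-2-ene | CC(C)=CCBr | starting material
7 | (2,6-dimethoxycyclohexa-2,5-dien-1-yl)lithium | [Li]C1C(OC)=CCC=C1OC | intermediate
8 | 1,5-dimethoxy-6-(3-methylbut-2-enyl)cyclohexa-1,4-diene | COC1=CCC=C(OC)C1CC=C(C)C | intermediate
9 | [2,6-dimethoxy-1-(3-methylbut-2-enyl)cyclohexa-2,5-dien-1-yl]lithium | COC1=CCC=C(OC)C1([Li])CC=C(C)C | intermediate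
10 | 1,5-dimethoxy-6-{[(2R,3S)-3-methyl-3-(4-methylpent-3-enyl)oxiran-2-yl]methyl}-6-(3-methylbut-2-enyl)cyclohexa-1,4-diene | COC1=CCC=C(OC)C1(CC=C(C)C)C[C@H]2O[C@@]2(C)CCC=C(C)C | intermediate
11 | bridged methyl ketal of 13: C9 carries OMe and an oxygen bridge to C7 (ring B boat), C3=C4 methyl enol ether kept | CC(C)=CCC[C@]1(C)[C@H]3C[C@]2(CC=C(C)C)[C@](OC)(O3)[C@H]1CC=C2OC | intermediate
12 | C7-exo trimethylsilyl ether of 13 | CC(C)=CCC[C@]1(C)[C@H](O[Si](C)(C)C)C[C@]2(CC=C(C)C)C(=O)[C@H]1CC=C2OC | intermediate
13 | 7-exo-hydroxy-4-methoxy-8-methyl-5-(3-methylbut-2-enyl)-8-(4-methylpent-3-enyl)bicyclo[3.3.1]non-3-en-9-one (C8 chain axial and syn to C9, C8 methyl equatorial, C1-H) | CC(C)=CCC[C@]1(C)[C@H](O)C[C@]2(CC=C(C)C)C(=O)[C@H]1CC=C2OC | intermediate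
14 | C2 tert-butylperoxy derivative of 13 (C2 configuration not defined) | CC(C)=CCC[C@]1(C)[C@H](O)C[C@]2(CC=C(C)C)C(=O)[C@H]1C(OOC(C)(C)C)C=C2OC | intermediate
15 | 7-exo-hydroxy-4-methoxy-8-methyl-5-(3-methylbut-2-enyl)-8-(4-methylpent-3-enyl)bicyclo[3.3.1]non-3-ene-2,9-dione | CC(C)=CCC[C@]1(C)[C@H](O)C[C@]2(CC=C(C)C)C(=O)[C@H]1C(=O)C=C2OC | intermediate
16 | 4-methoxy-8-methyl-5-(3-methylbut-2-enyl)-8-(4-methylpent-3-enyl)bicyclo[3.3.1]non-3-ene-2,7,9-trione | CC(C)=CCC[C@]1(C)C(=O)C[C@]2(CC=C(C)C)C(=O)[C@H]1C(=O)C=C2OC | intermediate
17 | 4-methoxy-8-methyl-7-methylidene-5-(3-methylbut-2-enyl)-8-(4-methylpent-3-enyl)bicyclo[3.3.1]non-3-ene-2,9-dione | CC(C)=CCC[C@]1(C)C(=C)C[C@]2(CC=C(C)C)C(=O)[C@H]1C(=O)C=C2OC | intermediate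
18 | 1-bromo-2-methylprop-1-ene | CC(C)=CBr | starting material
19 | C7-endo (9-borabicyclo[3.3.1]nonan-9-yl)methyl derivative from 17 | CC(C)=CCC[C@]1(C)[C@@H](CB3C4CCCC3CCC4)C[C@]2(CC=C(C)C)C(=O)[C@H]1C(=O)C=C2OC | intermediate
20 | 4-methoxy-8-methyl-5,7-endo-bis(3-methylbut-2-enyl)-8-(4-methylpent-3-enyl)bicyclo[3.3.1]non-3-ene-2,9-dione | CC(C)=CCC[C@]1(C)[C@@H](CC=C(C)C)C[C@]2(CC=C(C)C)C(=O)[C@H]1C(=O)C=C2OC | intermediate
21 | C1 bridgehead lithium derivative of 20 | CC(C)=CCC[C@]1(C)[C@@H](CC=C(C)C)C[C@]2(CC=C(C)C)C(=O)[C@@]1([Li])C(=O)C=C2OC | intermediate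
22 | 4-methoxy-8-methyl-1,5,7-endo-tris(3-methylbut-2-enyl)-8-(4-methylpent-3-enyl)bicyclo[3.3.1]non-3-ene-2,9-dione | CC(C)=CCC[C@]1(C)[C@@H](CC=C(C)C)C[C@]2(CC=C(C)C)C(=O)[C@@]1(CC=C(C)C)C(=O)C=C2OC | intermediate
23 | 3,4-dihydroxybenzoic acid | OC(=O)c1ccc(O)c(O)c1 | starting material
24 | tert-butyldimethylsilyl 3,4-bis(tert-butyldimethylsilyloxy)benzoate | CC(C)(C)[Si](C)(C)OC(=O)c1ccc(O[Si](C)(C)C(C)(C)C)c(O[Si](C)(C)C(C)(C)C)c1 | intermediate
25 | 3,4-bis(tert-butyldimethylsilyloxy)benzoic acid | OC(=O)c1ccc(O[Si](C)(C)C(C)(C)C)c(O[Si](C)(C)C(C)(C)C)c1 | intermediate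
26 | 3,4-bis(tert-butyldimethylsilyloxy)benzoyl chloride | ClC(=O)c1ccc(O[Si](C)(C)C(C)(C)C)c(O[Si](C)(C)C(C)(C)C)c1 | intermediate
27 | C3 vinyllithium derivative of 22 | CC(C)=CCC[C@]1(C)[C@@H](CC=C(C)C)C[C@]2(CC=C(C)C)C(=O)[C@@]1(CC=C(C)C)C(=O)C([Li])=C2OC | intermediate
28 | 3-[3,4-bis(tert-butyldimethylsilyloxy)benzoyl]-4-methoxy-8-methyl-1,5,7-endo-tris(3-methylbut-2-enyl)-8-(4-methylpent-3-enyl)bicyclo[3.3.1]non-3-ene-2,9-dione | CC(C)=CCC[C@]1(C)[C@@H](CC=C(C)C)C[C@]2(CC=C(C)C)C(=O)[C@@]1(CC=C(C)C)C(=O)C(C(=O)c1ccc(O[Si](C)(C)C(C)(C)C)c(O[Si](C)(C)C(C)(C)C)c1)=C2OC | intermediate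
29 | 3-(3,4-dihydroxybenzoyl)-4-methoxy-8-methyl-1,5,7-endo-tris(3-methylbut-2-enyl)-8-(4-methylpent-3-enyl)bicyclo[3.3.1]non-3-ene-2,9-dione | CC(C)=CCC[C@]1(C)[C@@H](CC=C(C)C)C[C@]2(CC=C(C)C)C(=O)[C@@]1(CC=C(C)C)C(=O)C(C(=O)c1ccc(O)c(O)c1)=C2OC | intermediate
30 | (1S,5S,7S,8R)-3-(3,4-dihydroxybenzoyl)-4-hydroxy-8-methyl-1,5,7-tris(3-methylbut-2-enyl)-8-(4-methylpent-3-enyl)bicyclo[3.3.1]non-3-ene-2,9-dione (CNP0108469.1) | CC(C)=CCC[C@]1(C)[C@@H](CC=C(C)C)C[C@]2(CC=C(C)C)C(=O)[C@@]1(CC=C(C)C)C(=O)C(C(=O)c1ccc(O)c(O)c1)=C2O | target

## Step count and least certain steps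

Total step count: 15. Longest linear sequence: 11 steps (steps 1, 2, 5 to 11, 14, 15 from nerol; the same number from 1,3-dimethoxybenzene through steps 3 to 11, 14, 15).

**Step 6 (key step).** The cyclisation itself rests on a close known reaction type. The one-flask unmasking is the weaker part: iodide-mediated demethylation may fail to stay confined to the bridged ketal and may also attack the C4 methyl enol ether, or the ketal may open incompletely. A second risk is imperfect selection between the two enol ether arms if the axial 4-methylpent-3-enyl group raises the energy of the chair. Fallback: starting from 10, the cyclisation is stopped after the Me3SiOTf stage and bridged ketal 11 is isolated, so that C9 and the C7 oxygen stay protected. Compound 11 is oxidised at C2 under the conditions of step 7 to the bridged ketal vinylogous ester F1. The ketal is then opened with bromodimethylborane at −78 °C and aqueous NaHCO3, which no longer has an enol ether to compete with. This returns to the route at 15.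

**Step 9.** The basic ylide may enolise the hindered C7 ketone toward C6 and stall, or attack the C2/C9 dicarbonyl unit, opening ring A by a retro-Claisen path. Fallback: the order is changed so that methylenation comes before the C2 carbonyl exists. From 13, oxidation with SO3·pyridine, DMSO and Et3N gives the C7 ketone enol ether F2. Wittig methylenation gives the C7 methylidene enol ether F3. The allylic oxidation of step 7 then returns to the route at 17.

**Step 10.** The borane may reduce the C2 or C9 carbonyl in competition with hydroboration. Transmetalation of the β-branched alkylborane next to a quaternary carbon may be slow enough for protodeboronation to take over. Facial control at C7 is lost if ring B reacts through a boat. Fallback without boron or palladium: from 16, indium powder and allyl bromide in THF/aqueous NH4Cl give the C7 tertiary homoallylic alcohol F4. Acylation with methyl chlorooxoacetate gives the methyl oxalate F5. Tin hydride reduction (Bu3SnH at high concentration, AIBN, toluene, 100 °C) generates the planar C7 radical, which takes hydrogen from the exo face to give the C7-endo allyl compound F6. Cross-metathesis with 2-methyl-2-butene (second-generation Hoveyda-Grubbs catalyst) returns to the route at 20. The high tin hydride concentration is meant to outrun 5-exo closure of the radical onto the C8 side chain.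

**Step 11.** Deprotonation may go to C3 in place of C1, or the bridgehead anion may be too hindered to alkylate, with the quaternary C8 and the boat of ring B next to it. Fallback: from 20, C3 is blocked first with lithium 2,2,6,6-tetramethylpiperidide and Me3SiCl, giving the C3-trimethylsilyl compound F7. Bridgehead lithiation with lithium diisopropylamide and prenyl bromide then gives the C3-silyl C1-prenyl compound F8. Bu4NF removes the vinylic silyl group and returns to the route at 22.

**Step 15.** Hot hydroxide may cause retro-Claisen loss of the aroyl group or ring opening, and the catecholate may oxidise. Fallback with two non-hydrolytic steps: from 28, HF·pyridine in THF removes the silyl groups and 29 is isolated. LiCl in DMSO at 120 °C then removes the O-methyl group by substitution at the methyl carbon and gives 30.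

## Further compounds

F1 | step 6 | bridged methyl ketal vinylogous ester, the C2 ketone of 11 | CC(C)=CCC[C@]1(C)[C@H]3C[C@]2(CC=C(C)C)[C@](OC)(O3)[C@H]1C(=O)C=C2OC
F2 | step 9 | 4-methoxy-8-methyl-5-(3-methylbut-2-enyl)-8-(4-methylpent-3-enyl)bicyclo[3.3.1]non-3-ene-7,9-dione | CC(C)=CCC[C@]1(C)C(=O)C[C@]2(CC=C(C)C)C(=O)[C@H]1CC=C2OC
F3 | step 9 | 4-methoxy-8-methyl-7-methylidene-5-(3-methylbut-2-enyl)-8-(4-methylpent-3-enyl)bicyclo[3.3.1]non-3-en-9-one | CC(C)=CCC[C@]1(C)C(=C)C[C@]2(CC=C(C)C)C(=O)[C@H]1CC=C2OC
F4 | step 10 | 7-exo-allyl-7-endo-hydroxy derivative of 16 | CC(C)=CCC[C@]1(C)[C@](O)(CC=C)C[C@]2(CC=C(C)C)C(=O)[C@H]1C(=O)C=C2OC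
F5 | step 10 | methyl oxalate of F4 | CC(C)=CCC[C@]1(C)[C@](OC(=O)C(=O)OC)(CC=C)C[C@]2(CC=C(C)C)C(=O)[C@H]1C(=O)C=C2OC
F6 | step 10 | 7-endo-allyl-4-methoxy-8-methyl-5-(3-methylbut-2-enyl)-8-(4-methylpent-3-enyl)bicyclo[3.3.1]non-3-ene-2,9-dione | CC(C)=CCC[C@]1(C)[C@@H](CC=C)C[C@]2(CC=C(C)C)C(=O)[C@H]1C(=O)C=C2OC
F7 | step 11 | 3-trimethylsilyl derivative of 20 | CC(C)=CCC[C@]1(C)[C@@H](CC=C(C)C)C[C@]2(CC=C(C)C)C(=O)[C@H]1C(=O)C([Si](C)(C)C)=C2OC
F8 | step 11 | 3-trimethylsilyl derivative of 22 | CC(C)=CCC[C@]1(C)[C@@H](CC=C(C)C)C[C@]2(CC=C(C)C)C(=O)[C@@]1(CC=C(C)C)C(=O)C([Si](C)(C)C)=C2OC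
F0 | step 15 | none | none
A1 | alternative 1 | (Z)-2-(tert-butyldimethylsilyloxy) diene with prenyl on C5 (C5=C9 geometry open) | CC(C)=CCC=C(O[Si](C)(C)C(C)(C)C)/C=C(/C)CCC=C(C)C
A2 | alternative 1 | 3-acryloyloxazolidin-2-one | C=CC(=O)N1CCOC1=O
A3 | alternative 1 | ring B keto imide with C7 and C8 set | CC(C)=CCC[C@]1(C)[C@@H](C(=O)N2CCOC2=O)C[C@@H](CC=C(C)C)C(=O)C1
A4 | alternative 2 | ring B ketone with C5 aldehyde and C1 aryl propargyl silyl ether | CC(C)=CCC[C@]1(C)[C@@H](CC=C(C)C)C[C@@](CC=C(C)C)(C=O)C(=O)[C@@]1(CC=C(C)C)[C@H](O[Si](C)(C)C(C)(C)C)C#Cc1ccc(O[Si](C)(C)C(C)(C)C)c(O[Si](C)(C)C(C)(C)C)c1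
A5 | alternative 2 | bicyclic 3-aroyl-3-ene with C2 silyl ether | CC(C)=CCC[C@]1(C)[C@@H](CC=C(C)C)C[C@]2(CC=C(C)C)C(=O)[C@@]1(CC=C(C)C)[C@H](O[Si](C)(C)C(C)(C)C)C(C(=O)c1ccc(O[Si](C)(C)C(C)(C)C)c(O[Si](C)(C)C(C)(C)C)c1)=C2
A6 | alternative 3 | ring B silyl enol ether with C5 ethoxyalkynone | CC(C)=CCC[C@]1(C)[C@@H](CC=C(C)C)C[C@@](CC=C(C)C)(C(=O)C#COCC)C(O[Si](C)(C)C(C)(C)C)=C1CC=C(C)C
A7 | alternative 3 | bicyclic 2-ethoxy enone (protected 2,4,9-trione) | CC(C)=CCC[C@]1(C)[C@@H](CC=C(C)C)C[C@]2(CC=C(C)C)C(=O)[C@@]1(CC=C(C)C)C(OCC)=CC2=O
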